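In the theta flask substrate and partner were charged in equal amounts, and the candidate steps that use substrate use partner one for one, so [substrate] and [partner] stayed equal. My first question was how much of them stood in the flask at the time asked.

| flask | substrate | partner | temperature | remark | time |
|---|---|---|---|---|---|
| theta | 0.050 M | 1 equiv | 0 °C | the very flask that is asked about, followed so far |  |
| zeta | 0.10 M | 1 equiv | −15 °C | run made earlier |  |
| flask | 0.050 M | 1.00 equiv | 0 °C |  | 30 min |

| run | time / min | target / % | substrate / % |
|---|---|---|---|
| theta | 3.00 | 28 | 37 |
| theta | 6.00 | 31 | 20 |
| theta | 10.0 | 36 | 15 |
| theta | 12.0 | 37 | 14 |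
| theta | 15.0 | 37 | 13 |
| theta | 20.0 | 41 | 6 |
| zeta | 0.667 | 7 | 83 |
| zeta | 1.00 | 11 | 75 |
| zeta | 2.00 | 13 | 63 |
| zeta | 3.00 | 16 | 53 |
| zeta | 5.00 | 20 | 40 |
| zeta | 8.00 | 23 | 30 |

(standard deviation of a reading: 1.5 percentage points)

- west: at 30 min add substrate, 50.0% of the amount charged, then wait 15 min
- south: at 30 min raise the temperature by 20 K, then wait 15 min
- south-west: change nothing and wait 15 min more
- south-east: at 30 min add partner, 50.0% of the amount charged, then wait 15 min

- what is said of target includes crystals
- crystals is a solid; its amount is given per volume of the solution
- what is added takes up no volume worth counting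
- the analysis behind the earlier runs scatters by 1.5 percentage points, standard deviation
- candidate steps: crystals <-> target; substrate + partner -> isomer of the product A; substrate + partner -> target; substrate + partner -> second isomer; target <-> isomer of the product B

- target, in percent of the substrate first charged, at 30 min
- what to do for the largest gain in target; "none" if nothing gains more than 2 percentage points (west / south / south-west / south-east / none)
- target present, in percent of the substrate first charged, after south
- target present, in percent of the substrate first charged, after south-west

I counted half-times. If the loss runs as [substrate][partner] and the two stay equal, the fraction left after n half-times is one over one plus n, where a half-time is the time to reach half the charge. The theta reading of 15% at 10.0 min gave a half-time of 1.76 min, and the reading at 3.00 min gave 1.76 min. So at 30 min the count stood at 17.0, with 5.56% left, and 15 min later 3.77% was left.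

What was that leftover worth? The last theta reading gave 0.436 target per substrate used, so I reckoned 41.2% target at 30 min. Waiting was worth 0.78 percentage points, less than the margin of 2 points. Using up the leftover was worth 2.4 points. Could warming beat that? The last zeta reading gave a share of 0.329, lower than the theta reading's, but that run differed in both temperature and amount, and target <-> isomer of the product B was a reversible candidate, so I could not size a rise by the count.

The forecast gave 41% (39% to 43.5%), 41.5% after south-west (39.5% to 44%) and 42.5% after south (37.5% to 46%), and it picked south-east: “The two additions are essentially tied; I choose partner.”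

The flask gave 40.7%, 41.4% after south-west and 47.1% after south, and the best move was south.

    crystals ⇌ target, rate k1*(cs1 - [target]) while solid is left; crystals form when [target] > cs1 (solubility = 35.0 mM, k = 0.0472 s⁻¹)
    substrate + partner → isomer of the product A (k = 0.0621 L mol⁻¹ s⁻¹, Ea = 43.0 kJ mol⁻¹)
    substrate + partner → target (k = 0.0935 L mol⁻¹ s⁻¹, Ea = 55.0 kJ mol⁻¹)
    substrate + partner → second isomer (k = 0.0314 L mol⁻¹ s⁻¹, Ea = 65.0 kJ mol⁻¹)
    target ⇌ isomer of the product B (K = 0.161, k = 0.0175 s⁻¹, Ea = 74.0 kJ mol⁻¹, ΔH = −42.0 kJ mol⁻¹)
    (constants at 0 °C)

The theta flask held 5.6% substrate at 30.0 min, against my 5.56%, yet south raised target by 6.5 points, more than that leftover, while isomer of the product B stood at 6.54%. In the theta flask at the start, the step to target, with a half-life of 2.5 min by itself as charged, ran 1.5 times as fast as the loss to isomer of the product A, with 3.7 min. For the neighbour flask with 0.013 M substrate and the same equivalents and temperature, I scaled the half-time to 6.79 min, which gave 18.5% left at 30 min, and that flask held 19%.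

(All runs were computed on assumed constants.)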